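**Plan**

- Locants: dihydronaphthalene C1 (pyranonyl), C2 (CO2H), C3 (CO2Me), C4, C4a, C8a; ring A is the catechol ring, ring B the carbocycle, ring C the pyranone (primed locants).
- Retrosynthesis: the C2 carboxyl goes back to an aldehyde and the phenols and pyranone acid to methyl ethers and a tert-butyl ester. Ring B is then cut at C2–C3, followed by C4–C4a (alkyne–aryl), C1–C8a (aryl to enal β-carbon), the enal C=C, and ring C (oxalate plus 3-methylbut-2-enoate).
- Forward order: ring C is built first and its 4-methyl group grown into an enal. Ring A is joined at C1, then iodinated and alkynylated. Ring B is closed last, followed by oxidation and deprotection.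
- Enabling feature: C3 is the α-carbon of an acrylate whose β-carbon C4 sits on ring A and has no γ-hydrogen. The C3=C4–CO2Me unit can therefore be stored as an arylpropiolate, which a phosphine makes electrophilic at C3. C2 bears an exocyclic carbonyl carbon, so at the aldehyde level C2–H is the acidic and epimerisable site.
- Stereochemistry: C1 comes from a chiral-diene/rhodium 1,4-arylation of the enal. C2 comes from the ring closure under control of C1, backed by trans-equilibration of the aldehyde, and is then frozen by Pinnick oxidation, which also keeps the C2 acid distinct from the C3 methyl ester.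

Key step: step 8

Remark: the (R,R)-diene ligand is assumed to deliver the aryl group to the Re face of the enal β-carbon (needed for S-configured 11); if the sense is opposite on this substrate, the commercial (S,S)-antipode is used with no other change.

**Step 1**
Reactants: 1 dimethyl oxalate; 2 methyl 3-methylbut-2-enoate
Product: 5 4-methyl-2-oxo-2H-pyran-6-carboxylic acid, via potassium dienolate of dimethyl 4-methyl-2-oxohex-4-enedioate 3 (not isolated), via methyl 4-methyl-2-oxo-2H-pyran-6-carboxylate 4 (not isolated)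
Conditions: KOtBu, THF, 0 °C to rt; then conc. aq. HCl, 90 °C
Reagents that add atoms: water, O
Why: Vinylogous Claisen condensation of the dienolate of 2 at its γ-carbon with 1, then acid-promoted enol lactonisation onto the Z-placed ester and ester hydrolysis, the classical route to 2-pyranone-6-carboxylic acids; no stereocentre.

**Step 2**
Reactants: 5 4-methyl-2-oxo-2H-pyran-6-carboxylic acid
Product: 6 tert-butyl 4-methyl-2-oxo-2H-pyran-6-carboxylate
Conditions: tert-butyl 2,2,2-trichloroacetimidate (2 equiv), BF3·OEt2 (cat.), THF/cyclohexane, rt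
Reagents that add atoms: tert-butyl 2,2,2-trichloroacetimidate, CC(C)(C)OC(=N)C(Cl)(Cl)Cl
Why: Imidate esterification (acid-catalysed tert-butyl transfer) leaves the lactone untouched and gives an ester that stays distinct from the C3 methyl ester to the end.

**Step 3**
Reactants: 6 tert-butyl 4-methyl-2-oxo-2H-pyran-6-carboxylate
Product: 7 tert-butyl 4-formyl-2-oxo-2H-pyran-6-carboxylate
Conditions: SeO2 (1.3 equiv), 1,4-dioxane, 100 °C
Reagents that add atoms: selenium dioxide, O=[Se]=O
Why: Riley oxidation of the vinylogously activated 4-methyl group, as for 4-methylcoumarins, should stop at the aldehyde.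

**Step 4**
Reactants: 7 tert-butyl 4-formyl-2-oxo-2H-pyran-6-carboxylate; 8 (triphenylphosphoranylidene)acetaldehyde
Product: 9 tert-butyl 2-oxo-4-[(E)-3-oxoprop-1-en-1-yl]-2H-pyran-6-carboxylate
Conditions: toluene, 60 °C
Reagents that add atoms: none
Why: Wittig reaction of the stabilised formyl ylide with the more electrophilic heteroaryl aldehyde should give the E-enal.

**Step 5**
Reactants: 9 tert-butyl 2-oxo-4-[(E)-3-oxoprop-1-en-1-yl]-2H-pyran-6-carboxylate; 10 (3,4-dimethoxyphenyl)boronic acid
Product: 11 tert-butyl 4-[(1S)-1-(3,4-dimethoxyphenyl)-3-oxopropyl]-2-oxo-2H-pyran-6-carboxylate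
Conditions: [RhCl(C2H4)2]2 (2.5 mol%), (1R,4R)-2,5-diphenylbicyclo[2.2.2]octa-2,5-diene (5.5 mol%), KOH (10 mol%), 1,4-dioxane/H2O 10:1, 30 °C
Reagents that add atoms: none
Why: Hayashi–Miyaura reaction: the aryl–rhodium species adds 1,4 to the enal (diene ligands favour 1,4- over 1,2-addition) and the chiral diene directs the aryl group to the Re face of the β-carbon, which sets C1 as S in 11.

**Step 6**
Reactants: 11 tert-butyl 4-[(1S)-1-(3,4-dimethoxyphenyl)-3-oxopropyl]-2-oxo-2H-pyran-6-carboxylate
Product: 12 tert-butyl 4-[(1R)-1-(2-iodo-4,5-dimethoxyphenyl)-3-oxopropyl]-2-oxo-2H-pyran-6-carboxylate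
Conditions: NIS (1.1 equiv), TFA (20 mol%), MeCN, 0 °C to rt, dark
Reagents that add atoms: N-iodosuccinimide, O=C1CCC(=O)N1I
Why: Electrophilic aromatic iodination goes para to a methoxy group and ortho to the side chain, the usual site in 4-alkylveratroles; C1 is not touched, and its descriptor becomes R only because iodine raises the CIP rank of the aryl group.

**Step 7**
Reactants: 12 tert-butyl 4-[(1R)-1-(2-iodo-4,5-dimethoxyphenyl)-3-oxopropyl]-2-oxo-2H-pyran-6-carboxylate; 13 methyl propiolate
Product: 14 tert-butyl 4-[(1R)-1-[4,5-dimethoxy-2-(3-methoxy-3-oxoprop-1-yn-1-yl)phenyl]-3-oxopropyl]-2-oxo-2H-pyran-6-carboxylate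
Conditions: PdCl2(PPh3)2 (5 mol%), CuI (10 mol%), K2CO3 (2 equiv), THF, 50 °C, slow addition of 13 (3 equiv)
Reagents that add atoms: none
Why: Sonogashira coupling with the inorganic base K2CO3, which avoids amine addition to the propiolate, should place the alkynoate on C4a.

**Step 8**
Reactants: 14 tert-butyl 4-[(1R)-1-[4,5-dimethoxy-2-(3-methoxy-3-oxoprop-1-yn-1-yl)phenyl]-3-oxopropyl]-2-oxo-2H-pyran-6-carboxylate
Product: 17 tert-butyl 4-[(1R,2S)-2-formyl-6,7-dimethoxy-3-(methoxycarbonyl)-1,2-dihydronaphthalen-1-yl]-2-oxo-2H-pyran-6-carboxylate, via vinylphosphonium aldehyde enolate zwitterion 15 (not isolated), via cyclised phosphonium ester enolate 16 (not isolated)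
Conditions: PBu3 (20 mol%), AcOH (50 mol%), NaOAc (50 mol%), toluene (0.02 M), 80 °C
Reagents that add atoms: none
Why: Proposed new method: PBu3 adds to C4 of the alkynoate (the carbon on ring A, with no γ-hydrogen, so only α-umpolung is open), AcOH protonates the C3 vinyl anion to the β-phosphonio acrylate, and the acetate-generated aldehyde enolate at C2 (15) attacks C3, the only electrophilic carbon left; proton shift from C3 to the ylide carbon C4 (16) and β-elimination of PBu3 then release the C3=C4 cinnamate and the catalyst. The closest known reaction type is the phosphine-catalysed α-addition (anti-Michael, umpolung) of N–H and 1,3-dicarbonyl C–H pronucleophiles to alkynoates, here made intramolecular and extended to a singly activated aldehyde. Ring B closes in a 6-endo-trig mode on the vinylphosphonium (formally 6-endo-dig on the alkyne). C1 is not touched, since its C–H is far less acidic than the aldehyde α-C–H under the acetate buffer; the new C2 centre is set by C1, because the enolate should react in the conformer with C1–H eclipsing the enolate double bond (A1,3 strain) so that C3 bonds anti to the pyranone, and the enolisable aldehyde centre is in any case under thermodynamic control, which favours the trans-diaxial arrangement. The step needs α-attack (six-membered ring) over the normal β-attack (5-exo-dig Michael closure onto C4) and C- over O-alkylation: the first should be secured because the enolate exists only in a buffered medium in which the cationic vinylphosphonium is far more electrophilic than the neutral ynoate, the second by ring size (six against eight).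

**Step 9**
Reactants: 17 tert-butyl 4-[(1R,2S)-2-formyl-6,7-dimethoxy-3-(methoxycarbonyl)-1,2-dihydronaphthalen-1-yl]-2-oxo-2H-pyran-6-carboxylate
Product: 18 (1R,2S)-1-[6-(tert-butoxycarbonyl)-2-oxo-2H-pyran-4-yl]-6,7-dimethoxy-3-(methoxycarbonyl)-1,2-dihydronaphthalene-2-carboxylic acid
Conditions: NaClO2, NaH2PO4, 2-methyl-2-butene, t-BuOH/H2O, 0 °C to rt
Reagents that add atoms: sodium chlorite, [Na+].[O-]Cl=O
Why: Pinnick oxidation at buffered pH should convert the aldehyde into the acid without epimerising C2 or touching the alkene, the alkene scavenger removing HOCl.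

**Step 10**
Reactants: 18 (1R,2S)-1-[6-(tert-butoxycarbonyl)-2-oxo-2H-pyran-4-yl]-6,7-dimethoxy-3-(methoxycarbonyl)-1,2-dihydronaphthalene-2-carboxylic acid
Product: 19 4-[(1R,2S)-2-carboxy-6,7-dihydroxy-3-(methoxycarbonyl)-1,2-dihydronaphthalen-1-yl]-2-oxo-2H-pyran-6-carboxylic acid
Conditions: BBr3 (8 equiv), CH2Cl2, −78 to 0 °C; then H2O, 0 °C
Reagents that add atoms: none
Why: BBr3 should cleave the two aryl methyl ethers and the tert-butyl ester by Lewis acid-assisted O–alkyl cleavage while the conjugated methyl ester survives at low temperature; no stereocentre is involved.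

**Compound list**

1 | dimethyl oxalate | COC(=O)C(=O)OC | starting material
2 | methyl 3-methylbut-2-enoate | COC(=O)C=C(C)C | starting material
3 | potassium dienolate of dimethyl 4-methyl-2-oxohex-4-enedioate (alkene isomers interconvert; the 4Z form lactonises) | COC(=O)C([O-])=CC(C)=CC(=O)OC.[K+] | intermediate
4 | methyl 4-methyl-2-oxo-2H-pyran-6-carboxylate | Cc1cc(=O)oc(C(=O)OC)c1 | intermediate
5 | 4-methyl-2-oxo-2H-pyran-6-carboxylic acid | Cc1cc(=O)oc(C(=O)O)c1 | intermediate
6 | tert-butyl 4-methyl-2-oxo-2H-pyran-6-carboxylate | Cc1cc(=O)oc(C(=O)OC(C)(C)C)c1 | intermediate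
7 | tert-butyl 4-formyl-2-oxo-2H-pyran-6-carboxylate | O=Cc1cc(=O)oc(C(=O)OC(C)(C)C)c1 | intermediate
8 | (triphenylphosphoranylidene)acetaldehyde | O=CC=P(c1ccccc1)(c1ccccc1)c1ccccc1 | starting material
9 | tert-butyl 2-oxo-4-[(E)-3-oxoprop-1-en-1-yl]-2H-pyran-6-carboxylate | O=C/C=C/c1cc(=O)oc(C(=O)OC(C)(C)C)c1 | intermediate
10 | (3,4-dimethoxyphenyl)boronic acid | COc1ccc(B(O)O)cc1OC | starting material
11 | tert-butyl 4-[(1S)-1-(3,4-dimethoxyphenyl)-3-oxopropyl]-2-oxo-2H-pyran-6-carboxylate | COc1ccc(cc1OC)[C@@H](c1cc(C(=O)OC(C)(C)C)oc(=O)c1)CC=O | intermediate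
12 | tert-butyl 4-[(1R)-1-(2-iodo-4,5-dimethoxyphenyl)-3-oxopropyl]-2-oxo-2H-pyran-6-carboxylate | COc1cc(I)c(cc1OC)[C@@H](c1cc(C(=O)OC(C)(C)C)oc(=O)c1)CC=O | intermediate
13 | methyl propiolate | C#CC(=O)OC | starting material
14 | tert-butyl 4-[(1R)-1-[4,5-dimethoxy-2-(3-methoxy-3-oxoprop-1-yn-1-yl)phenyl]-3-oxopropyl]-2-oxo-2H-pyran-6-carboxylate | COC(=O)C#Cc1cc(OC)c(OC)cc1[C@@H](c1cc(C(=O)OC(C)(C)C)oc(=O)c1)CC=O | intermediate
15 | vinylphosphonium aldehyde enolate zwitterion (PBu3 on C4, enolate at C2; alkene geometries not fixed) | CCCC[P+](CCCC)(CCCC)C(=CC(=O)OC)c1cc(OC)c(OC)cc1[C@@H](c1cc(C(=O)OC(C)(C)C)oc(=O)c1)C=C[O-] | intermediate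
16 | cyclised phosphonium ester enolate (C2–C3 bond formed, PBu3 still on C4, C4 configuration of no consequence) | COC([O-])=C1C([P+](CCCC)(CCCC)CCCC)c2cc(OC)c(OC)cc2[C@@H](c2cc(C(=O)OC(C)(C)C)oc(=O)c2)[C@@H]1C=O | intermediate
17 | tert-butyl 4-[(1R,2S)-2-formyl-6,7-dimethoxy-3-(methoxycarbonyl)-1,2-dihydronaphthalen-1-yl]-2-oxo-2H-pyran-6-carboxylate | COC(=O)C1=Cc2cc(OC)c(OC)cc2[C@@H](c2cc(C(=O)OC(C)(C)C)oc(=O)c2)[C@@H]1C=O | intermediate
18 | (1R,2S)-1-[6-(tert-butoxycarbonyl)-2-oxo-2H-pyran-4-yl]-6,7-dimethoxy-3-(methoxycarbonyl)-1,2-dihydronaphthalene-2-carboxylic acid | COC(=O)C1=Cc2cc(OC)c(OC)cc2[C@@H](c2cc(C(=O)OC(C)(C)C)oc(=O)c2)[C@@H]1C(=O)O | intermediate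
19 | 4-[(1R,2S)-2-carboxy-6,7-dihydroxy-3-(methoxycarbonyl)-1,2-dihydronaphthalen-1-yl]-2-oxo-2H-pyran-6-carboxylic acid | COC(=O)C1=Cc2cc(O)c(O)cc2[C@@H](c2cc(C(=O)O)oc(=O)c2)[C@@H]1C(=O)O | target

**Count**

Total step count: 10. Longest linear sequence: 10 steps (1 and 2 to 19; 8, 10 and 13 are bought).

**Steps most likely to fail**

1. Step 8 (Proposed new method). The aldehyde α-C–H may be deprotonated too slowly, so that phosphine-induced oligomerisation of the ynoate or base-type 5-exo closure onto C4 takes over. Fallback with known chemistry, from 12 back to 17: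
   - Heck coupling of 12 with methyl acrylate (Pd(OAc)2, P(o-tol)3, Et3N, MeCN, 80 °C) should give tert-butyl 4-[(1R)-1-{4,5-dimethoxy-2-[(E)-3-methoxy-3-oxoprop-1-en-1-yl]phenyl}-3-oxopropyl]-2-oxo-2H-pyran-6-carboxylate F1.
   - Bromine addition (Br2, CH2Cl2, −78 °C) should give the dibromide tert-butyl 4-[(1R)-1-[2-(1,2-dibromo-3-methoxy-3-oxopropyl)-4,5-dimethoxyphenyl]-3-oxopropyl]-2-oxo-2H-pyran-6-carboxylate F2.
   - Et3N should eliminate HBr to the (Z)-α-bromocinnamate tert-butyl 4-[(1R)-1-{2-[(Z)-2-bromo-3-methoxy-3-oxoprop-1-en-1-yl]-4,5-dimethoxyphenyl}-3-oxopropyl]-2-oxo-2H-pyran-6-carboxylate F3, with bromine cis to ring A.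
   - Palladium-catalysed intramolecular coupling of the vinyl bromide with the aldehyde enolate (PdCl2(PPh3)2, Cs2CO3, THF, 65 °C) would then close C2–C3 and give 17 after equilibration of the aldehyde centre.

2. Step 5. The aryl transfer may show poor facial selectivity, or 1,2-arylation of the aldehyde and protodeboronation may compete. Fallback, from 9 back to 11:
   - Heck arylation of 9 with 4-iodo-1,2-dimethoxybenzene (Pd(OAc)2, Bu4NCl, NaHCO3, DMF, 60 °C) should give the β,β-diaryl enal tert-butyl 4-[1-(3,4-dimethoxyphenyl)-3-oxoprop-1-en-1-yl]-2-oxo-2H-pyran-6-carboxylate F4 as an E/Z mixture.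
   - Iminium-catalysed transfer hydrogenation (chiral 5-benzyl-2-tert-butyl-3-methylimidazolidin-4-one trifluoroacetate, Hantzsch ester, CHCl3, −30 °C) reduces both alkene isomers convergently and should give 11, with the catalyst antipode chosen for the S centre.

3. Step 7. Base-promoted oligomerisation of methyl propiolate and conjugate additions may outrun coupling at the hindered iodide. Fallback, from 12 back to 14:
   - Sonogashira coupling with ethynyltrimethylsilane (PdCl2(PPh3)2, CuI, Et3N, THF, rt) should give tert-butyl 4-[(1R)-1-{4,5-dimethoxy-2-[(trimethylsilyl)ethynyl]phenyl}-3-oxopropyl]-2-oxo-2H-pyran-6-carboxylate F5.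
   - Buffered desilylation (Bu4NF, AcOH, THF, 0 °C) should give the terminal alkyne tert-butyl 4-[(1R)-1-(2-ethynyl-4,5-dimethoxyphenyl)-3-oxopropyl]-2-oxo-2H-pyran-6-carboxylate F6.
   - Oxidative methoxycarbonylation of the alkyne C–H (PdCl2 cat., CuCl2, NaOAc, CO 1 atm, MeOH, rt) should give 14.

**Further compounds**

F1 | step 8 | tert-butyl 4-[(1R)-1-{4,5-dimethoxy-2-[(E)-3-methoxy-3-oxoprop-1-en-1-yl]phenyl}-3-oxopropyl]-2-oxo-2H-pyran-6-carboxylate | COC(=O)/C=C/c1cc(OC)c(OC)cc1[C@@H](c1cc(C(=O)OC(C)(C)C)oc(=O)c1)CC=O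
F2 | step 8 | tert-butyl 4-[(1R)-1-[2-(1,2-dibromo-3-methoxy-3-oxopropyl)-4,5-dimethoxyphenyl]-3-oxopropyl]-2-oxo-2H-pyran-6-carboxylate | COC(=O)C(Br)C(Br)c1cc(OC)c(OC)cc1[C@@H](c1cc(C(=O)OC(C)(C)C)oc(=O)c1)CC=O
F3 | step 8 | tert-butyl 4-[(1R)-1-{2-[(Z)-2-bromo-3-methoxy-3-oxoprop-1-en-1-yl]-4,5-dimethoxyphenyl}-3-oxopropyl]-2-oxo-2H-pyran-6-carboxylate | COC(=O)/C(Br)=C/c1cc(OC)c(OC)cc1[C@@H](c1cc(C(=O)OC(C)(C)C)oc(=O)c1)CC=O
F4 | step 5 | tert-butyl 4-[1-(3,4-dimethoxyphenyl)-3-oxoprop-1-en-1-yl]-2-oxo-2H-pyran-6-carboxylate (E/Z mixture) | COc1ccc(cc1OC)C(=CC=O)c1cc(C(=O)OC(C)(C)C)oc(=O)c1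
F5 | step 7 | tert-butyl 4-[(1R)-1-{4,5-dimethoxy-2-[(trimethylsilyl)ethynyl]phenyl}-3-oxopropyl]-2-oxo-2H-pyran-6-carboxylate | C[Si](C)(C)C#Cc1cc(OC)c(OC)cc1[C@@H](c1cc(C(=O)OC(C)(C)C)oc(=O)c1)CC=O
F6 | step 7 | tert-butyl 4-[(1R)-1-(2-ethynyl-4,5-dimethoxyphenyl)-3-oxopropyl]-2-oxo-2H-pyran-6-carboxylate | C#Cc1cc(OC)c(OC)cc1[C@@H](c1cc(C(=O)OC(C)(C)C)oc(=O)c1)CC=O
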